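The bond that everything rests on is C4a–C11a, which fuses dihydropyran ring A to nine-membered ring B: C11a is alpha to C1 (carboxyl level) and C4a ends the allyl unit C3–C4=C4a, so this bond is the new sigma bond of an ester-enolate [3,3] shift across C1–O2–C3. One enantioselective boron-enolate Ireland–Claisen rearrangement of an achiral 13-membered triene lactone forms it, contracts the macrocycle to ring B and sets both fusion stereocentres (trans), leaving a C1 acid and a C3/C4/C12 acrylate for ring A. The precursor already holds the E-C7=C8 olefin, the C11 methylidene and a Z-acrylate with C5 anti to the lactone carbon C3.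

Key step: step 13

Remarks and assumptions:
- Numbering: ring A is C1(OAc)–O2–C3=C4–C4a–C11a; ring B is C4a–C5–C6–C7(Me)–C8–C9–C10–C11(=CH2)–C11a; the side chain is C12–C15.
- Lactone 20 and acid 23 were checked against the target: the Z-acrylate and a chair transition state give the trans fusion with C4a S and C11a R, so neither structure needs correction.
- The (4S,5S)-bromoborane of step 13 is BrB1N(S(=O)(=O)c2cc(cc(c2)C(F)(F)F)C(F)(F)F)[C@@H](c2ccccc2)[C@H](c2ccccc2)N1S(=O)(=O)c1cc(cc(c1)C(F)(F)F)C(F)(F)F, prepared beforehand from the bis-sulfonamide and BBr3. It is assumed to give the (4aS,11aR) acid; if the first run shows the opposite sense, the (4R,5R)-reagent is used and nothing else changes.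
- Compounds 18, 31 and 35 are taken as purchased.

Step 1
Reactants: 1 geranyl acetate
Product: 2 6,7-epoxygeranyl acetate (racemic)
Conditions: mCPBA, CH2Cl2, 0 °C
Reagents that add atoms: 3-chloroperoxybenzoic acid, OOC(=O)c1cccc(Cl)c1
Why: Prilezhaev epoxidation should occur at the distal trisubstituted olefin, since the 2,3-olefin is deactivated by the allylic acetate; the racemic epoxide centre is destroyed in step 2.

Step 2
Reactants: 2 6,7-epoxygeranyl acetate
Product: 3 (2E)-3-methyl-6-oxohex-2-en-1-yl acetate
Conditions: H5IO6, THF/H2O, 0 °C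
Reagents that add atoms: none
Why: Periodic acid should open the epoxide to the diol and cleave it in the same pot (glycol cleavage), leaving the E-olefin and the acetate untouched.

Step 3
Reactants: 3 (2E)-3-methyl-6-oxohex-2-en-1-yl acetate
Product: 5 (2E)-6,6-dimethoxy-3-methylhex-2-en-1-ol, via acetal acetate 4 (not isolated)
Conditions: HC(OMe)3, PPTS (cat.), MeOH, rt; then K2CO3 (cat.), rt
Reagents that add atoms: trimethyl orthoformate, COC(OC)OC; methanol, CO
Why: Acid-catalysed acetalisation masks the aldehyde against the organolithium of step 5, and carbonate-catalysed transesterification then frees the allylic alcohol without touching the acetal.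

Step 4
Reactants: 5 (2E)-6,6-dimethoxy-3-methylhex-2-en-1-ol
Product: 7 (2E)-1-bromo-6,6-dimethoxy-3-methylhex-2-ene, via allylic mesylate 6 (not isolated)
Conditions: MsCl, Et3N, THF, −40 °C; then LiBr, 0 °C
Reagents that add atoms: lithium bromide LiBr, [Li+].[Br-]
Why: Mesylation followed by SN2 displacement with bromide is non-acidic, so the acetal and the E-olefin geometry should be kept.

Step 5
Reactants: 7 (2E)-1-bromo-6,6-dimethoxy-3-methylhex-2-ene; 8 3-methylbut-3-en-1-ol
Product: 10 (6E)-10,10-dimethoxy-7-methyl-3-methylidenedec-6-en-1-ol, via dilithio dianion 9 (not isolated)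
Conditions: 8, n-BuLi (2.2 equiv), TMEDA, Et2O, 0 °C to rt; then 7, THF, −78 °C
Reagents that add atoms: 3-methylbut-3-en-1-ol (8), C=C(C)CCO
Why: Double deprotonation of 8 gives an alkoxide-bearing 2-substituted allyl anion whose SN2 alkylation at the former methyl carbon by the primary allylic bromide forms C9–C10 and delivers the C11 methylidene directly (dianion alkylation).

Step 6
Reactants: 10 (6E)-10,10-dimethoxy-7-methyl-3-methylidenedec-6-en-1-ol
Product: 11 (4E)-10-hydroxy-4-methyl-8-methylidenedec-4-enal
Conditions: PPTS (cat.), acetone/H2O, 45 °C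
Reagents that add atoms: water, O
Why: Mild acid hydrolysis of the dimethyl acetal should free the C4a aldehyde without isomerising either olefin.

Step 7
Reactants: 12 methyl 2-[bis(2,2,2-trifluoroethoxy)phosphoryl]acetate
Product: 13 methyl 2-[bis(2,2,2-trifluoroethoxy)phosphoryl]-2,2-dibromoacetate
Conditions: Br2, NaOH, H2O, 0 °C
Reagents that add atoms: bromine, BrBr
Why: Hypobromite bromination of the active methylene runs through to the dibromide, which avoids the mono/di mixtures of a direct monobromination.

Step 8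
Reactants: 13 methyl 2-[bis(2,2,2-trifluoroethoxy)phosphoryl]-2,2-dibromoacetate
Product: 14 methyl 2-[bis(2,2,2-trifluoroethoxy)phosphoryl]-2-bromoacetate (racemic)
Conditions: SnCl2·2H2O, EtOH/H2O, 0 °C
Reagents that add atoms: none
Why: SnCl2 should remove one bromine from the activated gem-dibromide and stop at the monobromide (reductive monodehalogenation).

Step 9
Reactants: 11 (4E)-10-hydroxy-4-methyl-8-methylidenedec-4-enal; 14 methyl 2-[bis(2,2,2-trifluoroethoxy)phosphoryl]-2-bromoacetate
Product: 15 methyl (2E,6E)-2-bromo-12-hydroxy-6-methyl-10-methylidenedodeca-2,6-dienoate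
Conditions: 14, KN(SiMe3)2, 18-crown-6, THF, −78 °C; then 11
Reagents that add atoms: bromophosphonate 14, COC(=O)C(Br)P(=O)(OCC(F)(F)F)OCC(F)(F)F
Why: Horner–Wadsworth–Emmons olefination of the Still–Gennari type (trifluoroethyl phosphonate, dissociated potassium counter-ion) should place the ester cis to C5 and bromine trans, the geometry the ring contraction needs; the free alcohol is not deprotonated by the phosphonate anion.

Step 10
Reactants: 15 methyl (2E,6E)-2-bromo-12-hydroxy-6-methyl-10-methylidenedodeca-2,6-dienoate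
Product: 17 (6E,10E)-11-bromo-12-methoxy-7-methyl-3-methylidene-12-oxododeca-6,10-dienoic acid, via aldehyde 16 (not isolated)
Conditions: TEMPO (cat.), PhI(OAc)2, MeCN/pH 7 buffer, rt
Reagents that add atoms: water, O
Why: Oxoammonium oxidation takes the primary alcohol through the aldehyde hydrate to the acid under near-neutral conditions that should tolerate the olefins and keep the methylidene out of conjugation.

Step 11
Reactants: 17 (6E,10E)-11-bromo-12-methoxy-7-methyl-3-methylidene-12-oxododeca-6,10-dienoic acid; 18 (tributylstannyl)methanol, Bu3SnCH2OH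
Product: 19 (6E,10Z)-11-(hydroxymethyl)-12-methoxy-7-methyl-3-methylidene-12-oxododeca-6,10-dienoic acid
Conditions: Pd(PPh3)4 (cat.), dioxane, 80 °C; aq. KF work-up
Reagents that add atoms: (tributylstannyl)methanol (18), CCCC[Sn](CCCC)(CCCC)CO
Why: Stille coupling (oxidative addition into the vinyl C–Br bond, hydroxymethyl transfer from tin, reductive elimination) proceeds with retention of olefin geometry and installs C3 as a free allylic alcohol anti to C5.

Step 12
Reactants: 19 (6E,10Z)-11-(hydroxymethyl)-12-methoxy-7-methyl-3-methylidene-12-oxododeca-6,10-dienoic acid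
Product: 20 methyl (3Z,7E)-7-methyl-11-methylidene-13-oxo-1-oxacyclotrideca-3,7-diene-3-carboxylate
Conditions: PPh3, DIAD, toluene/THF, slow addition at high dilution, 0 °C to rt
Reagents that add atoms: none
Why: Mitsunobu macrolactonisation activates the allylic alcohol and closes by carboxylate SN2 attack at primary C3, which avoids acyl activation and nucleophilic amine catalysts that could move the methylidene into conjugation or add to the 2-(acyloxymethyl)acrylate.

Step 13
Reactants: 20 methyl (3Z,7E)-7-methyl-11-methylidene-13-oxo-1-oxacyclotrideca-3,7-diene-3-carboxylate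
Product: 23 (1R,2S,5E)-2-(3-methoxy-3-oxoprop-1-en-2-yl)-5-methyl-9-methylidenecyclonon-5-ene-1-carboxylic acid (4aS,11aR in target numbering), via boron ketene acetal 21 (not isolated), via acyloxyborane 22 (not isolated)
Conditions: (4S,5S)-2-bromo-4,5-diphenyl-1,3-bis{[3,5-bis(trifluoromethyl)phenyl]sulfonyl}-1,3,2-diazaborolidine, i-Pr2NEt, CH2Cl2, −78 °C, then 4 °C; aq. work-up
Reagents that add atoms: none
Why: Boron–amine soft enolisation at C11a (alpha to the lactone carbonyl and allylic to the C11 methylidene) gives ketene acetal 21, whose C11a=C1–O2–C3–C4=C4a array undergoes a concerted [3,3] shift that forms C4a–C11a and cleaves O2–C3 (Ireland–Claisen rearrangement). The closest known reaction type is the Ireland–Claisen ring contraction of macrocyclic allylic lactones to carbocycles, run here with the chiral diazaborolidine enolate used for open-chain allyl esters. Ring B closes by transannular bond formation inside the 13-membered ring, a 13-to-9 contraction through a six-membered chair transition state in which the C6–C10 tether bridges two gauche, pseudo-equatorial positions. C4a is set by the acrylate geometry (C5 anti to C3, hence pseudo-equatorial) and C11a by the ketene acetal geometry (C11 anti to O2, the geometry that i-Pr2NEt in CH2Cl2 favours), which together give the trans relationship; the absolute sense comes from the C2-symmetric sulfonamide ligands on boron, which distinguish the two mirror-image chairs. The step needs chair over boat and alpha-enolisation without olefin migration; the substituents on C1 (O–B) and C4 (CO2Me) point apart only in the chair, and the hindered amine at low temperature should neither isomerise the methylidene nor add to the acrylate.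

Step 14
Reactants: 23 (1R,2S,5E)-2-(3-methoxy-3-oxoprop-1-en-2-yl)-5-methyl-9-methylidenecyclonon-5-ene-1-carboxylic acid
Product: 25 (1R,2S,5E)-2-(3-hydroxy-1-methoxy-1-oxopropan-2-yl)-5-methyl-9-methylidenecyclonon-5-ene-1-carboxylic acid (C4 epimers), via boronate 24 (not isolated)
Conditions: B2pin2, CuCl (cat.), Xantphos (cat.), NaOt-Bu (1.2 equiv), MeOH, THF, rt; then NaBO3·4H2O, THF/H2O
Reagents that add atoms: sodium perborate tetrahydrate NaBO3·4H2O, [Na+].[O-]OB=O.O.O.O.O
Why: Copper-catalysed conjugate borylation puts boron on C3 of the only electron-poor olefin (the substrate reacts as its sodium carboxylate) and perborate oxidation with retention gives the primary alcohol; the C4 centre formed is removed in step 15, and any lactonised material is reduced to the same triol.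

Step 15
Reactants: 25 hydroxy ester acid (C4 epimers)
Product: 26 2-[(1S,2R,5E)-2-(hydroxymethyl)-6-methyl-3-methylidenecyclonon-5-en-1-yl]propane-1,3-diol (4aS,11aR)
Conditions: LiAlH4, THF, 0 °C to reflux; aq. NaOH work-up
Reagents that add atoms: none
Why: Hydride reduction of carboxylate and ester leaves the olefins alone and turns C3 and C12 into two equivalent hydroxymethyl groups, so the later ring closure has no regiochemical issue.

Step 16
Reactants: 26 triol
Product: 28 (4aS,7E,11aR)-1-hydroxy-7-methyl-11-methylidene-1,4a,5,6,9,10,11,11a-octahydrocyclonona[c]pyran-4-carbaldehyde (C1 anomers), via trialdehyde 27 (not isolated)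
Conditions: (COCl)2, DMSO, CH2Cl2, −78 °C; i-Pr2NEt, −78 to −30 °C; aq. NaH2PO4
Reagents that add atoms: none
Why: Swern oxidation activates all three hydroxyls before base is added, so no lactol can form and be over-oxidised; the 2-substituted malondialdehyde then enolises and its enol oxygen adds to the C1 aldehyde (6-exo-trig hemiacetalisation, as in iridoid aglycones) to close ring A, either formyl group giving the same product.

Step 17
Reactants: 28 ring A lactol enal
Product: 29 (1R,4aS,7E,11aR)-4-formyl-7-methyl-11-methylidene-1,4a,5,6,9,10,11,11a-octahydrocyclonona[c]pyran-1-yl acetate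
Conditions: Ac2O, Et3N, DMAP (cat.), CH2Cl2, −20 °C
Reagents that add atoms: acetic anhydride, CC(=O)OC(C)=O
Why: DMAP-catalysed acylation of the equilibrating lactol should favour the anomer whose acetoxy group is anti to the C11a–C11 bond and pseudo-axial (anomeric effect), which is 1R; the vinylogous-formate enol ether is inert.

Step 18
Reactants: 29 C1 acetate enal
Product: 30 (1R,4aS,7S,8S,11aR)-7,8-epoxy-4-formyl-7-methyl-11-methylidene-decahydrocyclonona[c]pyran-1-yl acetate (C3=C4 retained)
Conditions: dimethyldioxirane (1.05 equiv), acetone/CH2Cl2, −40 °C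
Reagents that add atoms: dimethyldioxirane, CC1(C)OO1
Why: Dioxirane epoxidation should be fastest at the strained trisubstituted E-olefin, the methylidene being less nucleophilic and the enol ether deactivated by conjugation to the aldehyde; attack on the outer face of the E-cyclononene in its favoured conformer should give the 7S,8S epoxide.

Step 19
Reactants: 30 epoxy enal acetate; 31 (+)-B-allyldiisopinocampheylborane (from (−)-α-pinene)
Product: 33 (1R,4aS,7S,8S,11aR)-7,8-epoxy-4-[(1R)-1-hydroxybut-3-en-1-yl]-7-methyl-11-methylidene-decahydrocyclonona[c]pyran-1-yl acetate, via borinate 32 (not isolated)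
Conditions: 31, Et2O, −78 °C; then HOCH2CH2NH2, rt
Reagents that add atoms: (+)-B-allyldiisopinocampheylborane (31), C=CCB([C@@H]1[C@@H](C)[C@@H]2C[C@H](C1)C2(C)C)[C@@H]1[C@@H](C)[C@@H]2C[C@H](C1)C2(C)C
Why: Brown allylboration through a chair six-membered transition state is reagent-controlled, and the (−)-α-pinene-derived reagent should add to the aldehyde face that gives 12R; the neutral conditions and non-oxidative work-up spare acetate, epoxide and enol ether.

Step 20
Reactants: 33 homoallylic alcohol
Product: 34 (1R)-1-[(1R,4aS,7S,8S,11aR)-1-acetoxy-7,8-epoxy-7-methyl-11-methylidene-decahydrocyclonona[c]pyran-4-yl]but-3-en-1-yl acetate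
Conditions: Ac2O, Et3N, DMAP (cat.), CH2Cl2, 0 °C
Reagents that add atoms: acetic anhydride, CC(=O)OC(C)=O
Why: DMAP-catalysed acetylation of the secondary alcohol proceeds with retention at C12 and stabilises the allylic position next to the enol ether.

Step 21
Reactants: 34 diacetate; 35 methyl methacrylate
Product: 36 target, methyl (2E,5R)-5-acetoxy-5-[(1R,4aS,7S,8S,11aR)-1-acetoxy-7,8-epoxy-7-methyl-11-methylidene-decahydrocyclonona[c]pyran-4-yl]-2-methylpent-2-enoate
Conditions: 35 (excess), second-generation Hoveyda–Grubbs catalyst RuCl2(H2IMes)(=CH–C6H4-2-O-i-Pr) (cat.), CH2Cl2, 40 °C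
Reagents that add atoms: methyl methacrylate (35), C=C(C)C(=O)OC
Why: Olefin cross-metathesis of the monosubstituted olefin with excess methacrylate should give the E-trisubstituted enoate; the hindered methylidene and the trisubstituted enol ether should not engage, and ring closure onto C11 would need a bridgehead olefin at C4.

Compound list
1 | geranyl acetate | CC(C)=CCC/C(C)=C/COC(C)=O | starting material
2 | 6,7-epoxygeranyl acetate (racemic) | CC1(C)OC1CC/C(C)=C/COC(C)=O | intermediate
3 | (2E)-3-methyl-6-oxohex-2-en-1-yl acetate | O=CCC/C(C)=C/COC(C)=O | intermediate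
4 | (2E)-6,6-dimethoxy-3-methylhex-2-en-1-yl acetate (not isolated) | COC(OC)CC/C(C)=C/COC(C)=O | intermediate
5 | (2E)-6,6-dimethoxy-3-methylhex-2-en-1-ol | COC(OC)CC/C(C)=C/CO | intermediate
6 | (2E)-6,6-dimethoxy-3-methylhex-2-en-1-yl methanesulfonate (not isolated) | COC(OC)CC/C(C)=C/COS(C)(=O)=O | intermediate
7 | (2E)-1-bromo-6,6-dimethoxy-3-methylhex-2-ene | COC(OC)CC/C(C)=C/CBr | intermediate
8 | 3-methylbut-3-en-1-ol | C=C(C)CCO | starting material
9 | dilithio dianion of 8 (not isolated) | [Li]CC(=C)CCO[Li] | intermediate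
10 | (6E)-10,10-dimethoxy-7-methyl-3-methylidenedec-6-en-1-ol | OCCC(=C)CC/C=C(\C)CCC(OC)OC | intermediate
11 | (4E)-10-hydroxy-4-methyl-8-methylidenedec-4-enal | OCCC(=C)CC/C=C(\C)CCC=O | intermediate
12 | methyl 2-[bis(2,2,2-trifluoroethoxy)phosphoryl]acetate | COC(=O)CP(=O)(OCC(F)(F)F)OCC(F)(F)F | starting material
13 | methyl 2-[bis(2,2,2-trifluoroethoxy)phosphoryl]-2,2-dibromoacetate | COC(=O)C(Br)(Br)P(=O)(OCC(F)(F)F)OCC(F)(F)F | intermediate
14 | methyl 2-[bis(2,2,2-trifluoroethoxy)phosphoryl]-2-bromoacetate (racemic) | COC(=O)C(Br)P(=O)(OCC(F)(F)F)OCC(F)(F)F | intermediate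
15 | methyl (2E,6E)-2-bromo-12-hydroxy-6-methyl-10-methylidenedodeca-2,6-dienoate | OCCC(=C)CC/C=C(\C)CC/C=C(/Br)C(=O)OC | intermediate
16 | methyl (2E,6E)-2-bromo-6-methyl-10-methylidene-12-oxododeca-2,6-dienoate (not isolated) | O=CCC(=C)CC/C=C(\C)CC/C=C(/Br)C(=O)OC | intermediate
17 | (6E,10E)-11-bromo-12-methoxy-7-methyl-3-methylidene-12-oxododeca-6,10-dienoic acid | OC(=O)CC(=C)CC/C=C(\C)CC/C=C(/Br)C(=O)OC | intermediate
18 | (tributylstannyl)methanol, Bu3SnCH2OH | CCCC[Sn](CCCC)(CCCC)CO | starting material
19 | (6E,10Z)-11-(hydroxymethyl)-12-methoxy-7-methyl-3-methylidene-12-oxododeca-6,10-dienoic acid | OC(=O)CC(=C)CC/C=C(\C)CC/C=C(/CO)C(=O)OC | intermediate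
20 | methyl (3Z,7E)-7-methyl-11-methylidene-13-oxo-1-oxacyclotrideca-3,7-diene-3-carboxylate | O=C1OC/C(C(=O)OC)=C/CC/C(C)=C/CCC(=C)C1 | intermediate
21 | boron ketene acetal of 20, C11 cis to O–B, (4S,5S)-diazaborolidine (not isolated) | O1C/C(C(=O)OC)=C/CC/C(C)=C/CCC(=C)/C=C1\OB2N(S(=O)(=O)c3cc(cc(c3)C(F)(F)F)C(F)(F)F)[C@@H](c3ccccc3)[C@H](c3ccccc3)N2S(=O)(=O)c3cc(cc(c3)C(F)(F)F)C(F)(F)F | intermediate
22 | acyloxyborane of acid 23 (not isolated) | C=C1CC/C=C(\C)CC[C@H](C(=C)C(=O)OC)[C@H]1C(=O)OB2N(S(=O)(=O)c3cc(cc(c3)C(F)(F)F)C(F)(F)F)[C@@H](c3ccccc3)[C@H](c3ccccc3)N2S(=O)(=O)c3cc(cc(c3)C(F)(F)F)C(F)(F)F | intermediate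
23 | (1R,2S,5E)-2-(3-methoxy-3-oxoprop-1-en-2-yl)-5-methyl-9-methylidenecyclonon-5-ene-1-carboxylic acid | C=C1CC/C=C(\C)CC[C@H](C(=C)C(=O)OC)[C@H]1C(=O)O | intermediate
24 | C3 pinacol boronate of 23, C4 epimers (not isolated) | C=C1CC/C=C(\C)CC[C@H](C(CB2OC(C)(C)C(C)(C)O2)C(=O)OC)[C@H]1C(=O)O | intermediate
25 | (1R,2S,5E)-2-(3-hydroxy-1-methoxy-1-oxopropan-2-yl)-5-methyl-9-methylidenecyclonon-5-ene-1-carboxylic acid, C4 epimers | C=C1CC/C=C(\C)CC[C@H](C(CO)C(=O)OC)[C@H]1C(=O)O | intermediate
26 | 2-[(1S,2R,5E)-2-(hydroxymethyl)-6-methyl-3-methylidenecyclonon-5-en-1-yl]propane-1,3-diol | C=C1CC/C=C(\C)CC[C@H](C(CO)CO)[C@H]1CO | intermediate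
27 | trialdehyde from 26 (not isolated) | C=C1CC/C=C(\C)CC[C@H](C(C=O)C=O)[C@H]1C=O | intermediate
28 | (4aS,7E,11aR)-1-hydroxy-7-methyl-11-methylidene-1,4a,5,6,9,10,11,11a-octahydrocyclonona[c]pyran-4-carbaldehyde, C1 anomers | C=C1CC/C=C(\C)CC[C@@H]2C(C=O)=COC(O)[C@@H]12 | intermediate
29 | (1R,4aS,7E,11aR)-4-formyl-7-methyl-11-methylidene-1,4a,5,6,9,10,11,11a-octahydrocyclonona[c]pyran-1-yl acetate | C=C1CC/C=C(\C)CC[C@@H]2C(C=O)=CO[C@H](OC(C)=O)[C@@H]12 | intermediate
30 | (1R,4aS,7S,8S,11aR)-7,8-epoxy-4-formyl-7-methyl-11-methylidene-decahydrocyclonona[c]pyran-1-yl acetate | C=C1CC[C@@H]2O[C@@]2(C)CC[C@@H]2C(C=O)=CO[C@H](OC(C)=O)[C@@H]12 | intermediate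
31 | (+)-B-allyldiisopinocampheylborane, from (−)-α-pinene | C=CCB([C@@H]1[C@@H](C)[C@@H]2C[C@H](C1)C2(C)C)[C@@H]1[C@@H](C)[C@@H]2C[C@H](C1)C2(C)C | starting material
32 | diisopinocampheylborinate of alcohol 33 (not isolated) | C=C1CC[C@@H]2O[C@@]2(C)CC[C@@H]2C([C@@H](CC=C)OB([C@@H]3[C@@H](C)[C@@H]4C[C@H](C3)C4(C)C)[C@@H]3[C@@H](C)[C@@H]4C[C@H](C3)C4(C)C)=CO[C@H](OC(C)=O)[C@@H]12 | intermediate
33 | (12R)-homoallylic alcohol, C1 acetate, 7,8-epoxide | C=C1CC[C@@H]2O[C@@]2(C)CC[C@@H]2C([C@@H](CC=C)O)=CO[C@H](OC(C)=O)[C@@H]12 | intermediate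
34 | (12R)-homoallylic acetate, C1 acetate, 7,8-epoxide | C=C1CC[C@@H]2O[C@@]2(C)CC[C@@H]2C([C@@H](CC=C)OC(C)=O)=CO[C@H](OC(C)=O)[C@@H]12 | intermediate
35 | methyl methacrylate | C=C(C)C(=O)OC | starting material
36 | CNP0184381.4, methyl (2E,5R)-5-acetoxy-5-[(1R,4aS,7S,8S,11aR)-1-acetoxy-7,8-epoxy-7-methyl-11-methylidene-decahydrocyclonona[c]pyran-4-yl]-2-methylpent-2-enoate | C=C1CC[C@@H]2O[C@@]2(C)CC[C@@H]2C([C@@H](C/C=C(\C)C(=O)OC)OC(C)=O)=CO[C@H](OC(C)=O)[C@@H]12 | target

Total step count: 21. Longest linear sequence: 19 steps (steps 1–6 and 9–21, from geranyl acetate); the phosphonate branch is steps 7 and 8.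

Steps most likely to fail

Step 13. The boron ligands may discriminate the two chairs poorly, part of the material may leak through a boat or the other ketene acetal geometry (giving the cis acid), or the methylidene may migrate during enolisation. The fallback replaces reagent control by resolution and sets out from lactone 20. LiN(i-Pr)2 with Me3SiCl in THF/DMPU at −78 °C should give the trimethylsilyl ketene acetal F1 with the same C11-cis-to-oxygen geometry, which rearranges on warming. Mild acid hydrolysis should give the racemic trans acid F2. Crystallisation with 1-phenylethylamine (whichever enantiomer gives the less soluble salt of the wanted acid) should give the ammonium salt F3, and acidification returns to acid 23.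

Step 16. Half-oxidised material may lose the remaining activated hydroxyl by beta-elimination at the 2-substituted 1,3-diol, and the amine base may epimerise C11a or move the methylidene while the C1 aldehyde is free. The fallback closes ring A through a formyl ester and adjusts C12 afterwards; it sets out from acid 23. Mixed-anhydride activation (i-BuOCOCl, N-methylmorpholine) and NaBH4 should give the hydroxymethyl acrylate F4. Conjugate borylation and perborate oxidation as in step 14 should give the diol ester F5. Swern oxidation of the two hydroxyls gives a formyl ester that should cyclise onto the C1 aldehyde to the lactol ester F6. Silylation (t-BuMe2SiCl, imidazole) gives the silyl acetal F7, i-Bu2AlH at −78 °C the allylic alcohol F8, and MnO2 the silyl-protected enal F9. Bu4NF buffered with AcOH then returns to lactol enal 28.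

Step 18. The oxidant may attack the less favoured conformer of ring B and give the 7,8-epimeric epoxide, or may also touch the methylidene. The fallback moves the epoxidation ahead and puts it under reagent control; it sets out from triol 26. Shi epoxidation (KHSO5, K2CO3, MeCN/dimethoxymethane/H2O, 0 °C) with the fructose-derived ketone enantiomer that the spiro transition-state model assigns to the 7S,8S face (expected to be the L-series ketone) should give the epoxy triol F10. Swern oxidation and cyclisation as in step 16 should give the epoxy lactol enal F11, and acetylation as in step 17 returns to epoxy enal acetate 30.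

Further compounds
F1 | step 13 | trimethylsilyl ketene acetal of lactone 20 | O1C/C(C(=O)OC)=C/CC/C(C)=C/CCC(=C)/C=C1\O[Si](C)(C)C
F2 | step 13 | racemic trans acid (relative configuration shown) | C=C1CC/C=C(\C)CC[C@H](C(=C)C(=O)OC)[C@H]1C(=O)O
F3 | step 13 | 1-phenylethylammonium salt of acid 23 (the single amine enantiomer is drawn without its configuration) | C=C1CC/C=C(\C)CC[C@H](C(=C)C(=O)OC)[C@H]1C(=O)[O-].CC([NH3+])c1ccccc1
F4 | step 16 | methyl 2-[(1S,2R,5E)-2-(hydroxymethyl)-6-methyl-3-methylidenecyclonon-5-en-1-yl]prop-2-enoate | C=C1CC/C=C(\C)CC[C@H](C(=C)C(=O)OC)[C@H]1CO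
F5 | step 16 | methyl 3-hydroxy-2-[(1S,2R,5E)-2-(hydroxymethyl)-6-methyl-3-methylidenecyclonon-5-en-1-yl]propanoate (C4 epimers) | C=C1CC/C=C(\C)CC[C@H](C(CO)C(=O)OC)[C@H]1CO
F6 | step 16 | methyl (4aS,7E,11aR)-1-hydroxy-7-methyl-11-methylidene-1,4a,5,6,9,10,11,11a-octahydrocyclonona[c]pyran-4-carboxylate (C1 anomers) | C=C1CC/C=C(\C)CC[C@@H]2C(C(=O)OC)=COC(O)[C@@H]12
F7 | step 16 | C1 tert-butyldimethylsilyl acetal of F6 | C=C1CC/C=C(\C)CC[C@@H]2C(C(=O)OC)=COC(O[Si](C)(C)C(C)(C)C)[C@@H]12
F8 | step 16 | C12 allylic alcohol, C1 silyl acetal | C=C1CC/C=C(\C)CC[C@@H]2C(CO)=COC(O[Si](C)(C)C(C)(C)C)[C@@H]12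
F9 | step 16 | C12 enal, C1 silyl acetal | C=C1CC/C=C(\C)CC[C@@H]2C(C=O)=COC(O[Si](C)(C)C(C)(C)C)[C@@H]12
F10 | step 18 | (7S,8S)-epoxy triol | C=C1CC[C@@H]2O[C@@]2(C)CC[C@H](C(CO)CO)[C@H]1CO
F11 | step 18 | (7S,8S)-epoxy lactol enal (C1 anomers) | C=C1CC[C@@H]2O[C@@]2(C)CC[C@@H]2C(C=O)=COC(O)[C@@H]12
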